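**Overview**
Sauriol A (13) is the C2-symmetric (8R,8'R)-dibenzylbutane (lignan numbering: C7/C7' benzylic CH2, C8/C8' methine, C9/C9' methyl). The feature used is that each C8H(C9H3)–C7H2–aryl unit is the ring-opened form of a trans-2-alkyl-1-arylcyclopropane (ring C7–C8–C9) cut at its benzylic, unsubstituted C7–C9 bond.
13 ⇒ tetra-O-benzyl bis-cyclopropane 10: one hydrogenation opens both three-membered rings and frees the four phenols.
10 ⇒ (E,E)-diene 7 + 2 CH2 (from diiodomethane 8): twofold asymmetric methylene transfer forms C7–C9/C8–C9 and C7'–C9'/C8'–C9'; ring C7–C8–C9 closes first (vinylcyclopropane 9), ring C7'–C8'–C9' second, in the same flask.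
7 ⇒ E-alkenyl boronate 5 + E-alkenyl iodide 6 (C8–C8' bond, Suzuki–Miyaura); 6 ⇐ 5; 5 ⇐ aldehyde 3 + CH2(Bpin)2 4 (boron-Wittig); 3 ⇐ 5-hydroxyvanillin 1 + benzyl bromide 2.

Key step: step 5

Assumption: the sense of induction of the dipeptide-bound zinc carbenoid on diene 7 cannot be predicted with confidence; the route is written with the enantiomer of N-Boc-Val-Pro-OMe (D,D or L,L) found in a small-scale run to deliver the series drawn.

Step 1
Reactants: 1 3,4-dihydroxy-5-methoxybenzaldehyde; 2 benzyl bromide
Product: 3 3,4-bis(benzyloxy)-5-methoxybenzaldehyde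
Conditions: BnBr (2.4 equiv), K2CO3 (3 equiv), DMF, N2, 60 °C
Reagents that add atoms: benzyl bromide (compound 2), BrCc1ccccc1
Why: Williamson ether synthesis, in which both phenoxides of the catechol are alkylated at oxygen by the benzylic bromide under carbonate base that leaves the aldehyde untouched; no stereocentre is formed.

Step 2
Reactants: 3 3,4-bis(benzyloxy)-5-methoxybenzaldehyde; 4 bis[(pinacolato)boryl]methane
Product: 5 2-{(E)-2-[3,4-bis(benzyloxy)-5-methoxyphenyl]ethenyl}-4,4,5,5-tetramethyl-1,3,2-dioxaborolane
Conditions: 4 (1.2 equiv), lithium 2,2,6,6-tetramethylpiperidide (LiTMP, 1.2 equiv), THF, 0 °C; then 3, −78 °C → rt; H2O quench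
Reagents that add atoms: bis[(pinacolato)boryl]methane (compound 4), CC1(C)OB(CB2OC(C)(C)C(C)(C)O2)OC1(C)C
Why: Boron-Wittig olefination, in which the α-boryl carbanion of 4 adds to the non-enolisable aldehyde and the β-boryl alkoxide collapses by syn B–O elimination, which for aryl aldehydes should place the aryl group and the remaining boryl group trans (E alkene); no stereocentre is formed.

Step 3
Reactants: 5 alkenyl boronate (about half of the material from step 2)
Product: 6 1,2-bis(benzyloxy)-5-[(E)-2-iodoethenyl]-3-methoxybenzene
Conditions: NaOH (3 M aq.), then I2, THF, 0 °C → rt, dark; Na2S2O3 work-up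
Reagents that add atoms: iodine, II
Why: Base-mediated iododeboronation of an alkenyl boronate, in which iodine attacks the hydroxyboronate ate complex and replaces boron at the same carbon with retention of the E geometry, while the aryl ethers are inert to I2/NaOH at 0 °C; no stereocentre is formed.

Step 4
Reactants: 5 alkenyl boronate; 6 alkenyl iodide
Product: 7 (1E,3E)-1,4-bis[3,4-bis(benzyloxy)-5-methoxyphenyl]buta-1,3-diene
Conditions: Pd(PPh3)4 (5 mol %), K2CO3 (2 M aq.), THF, 65 °C, degassed, dark; recrystallisation
Reagents that add atoms: none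
Why: Suzuki–Miyaura cross-coupling, in which oxidative addition of the alkenyl iodide to zerovalent palladium and transmetalation of the alkenyl boronate both go with retention, so the C8–C8' bond forms with E,E geometry, and homocoupling of either partner gives the same symmetric diene; no stereocentre is formed.

Step 5
Reactants: 7 (E,E)-diene; 8 diiodomethane
Product: 10 (1S,1'S,2R,2'R)-2,2'-bis[3,4-bis(benzyloxy)-5-methoxyphenyl]-1,1'-bi(cyclopropane), via vinylcyclopropane 9 (not isolated)
Conditions: N-Boc-Val-Pro-OMe (3.0 equiv; D,D or L,L, as the single enantiomer that gives 10), Et2Zn (3.0 equiv), CH2Cl2, 0 °C; CH2I2 (3.3 equiv), 0 °C; then 7, −20 → 0 °C; aq. NH4Cl; meso isomer removed by chromatography or crystallisation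
Reagents that add atoms: diiodomethane (compound 8), ICI
Why: Proposed new method: the zinc amide formed from Et2Zn and the carbamate N–H of the valine residue is converted by CH2I2 into a ligand-bound iodomethylzinc carbenoid, which should hand CH2 to each electron-rich styrenyl C=C through the concerted three-centre (butterfly) transition state of the Simmons–Smith reaction; the closest known reaction type is the dipeptide-modified asymmetric Simmons–Smith cyclopropanation of unfunctionalised aryl alkenes, which has not been shown as a twofold transfer to a conjugated 1,4-diaryl diene. Each ring (C7–C8–C9 first, then C7'–C8'–C9' on vinylcyclopropane 9) closes by an intermolecular [2+1] cheletropic addition in which C7–C9 and C8–C9 form in the same event, so the E geometry is copied stereospecifically into the trans relation of C7 and C8. The absolute configuration of the four new stereocentres (C7 and C7' R, C8 and C8' S) rests on the chiral dipeptide on zinc alone, which must choose the same enantioface at both alkenes because the substrate has no directing group. Since the reagent acts twice on a C2-symmetric substrate, most mismatched events end in the meso (1R,1'S,2S,2'R) isomer, which is a separable diastereomer, so the isolated C2 isomer should be richer in the major enantiomer than a single transfer would give. The step also needs complete double transfer and no attack on the aryl ethers: the three oxygen donors on each ring make both alkenes nucleophilic, the cyclopropyl group makes 9 more so, and keeping Et2Zn no higher than the dipeptide suppresses the ligand-free, unselective carbenoid.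

Step 6
Reactants: 10 tetra-O-benzyl bis-cyclopropane
Product: 13 sauriol A [5,5'-((2R,3R)-2,3-dimethylbutane-1,4-diyl)bis(3-methoxybenzene-1,2-diol)], via tetraphenol bis-cyclopropane 11 (not isolated), via half-opened tetraphenol 12 (not isolated)
Conditions: H2 (1 atm, then 4 atm), 10% Pd/C, EtOAc/EtOH, 25 → 50 °C
Reagents that add atoms: none
Why: Heterogeneous hydrogenolysis, in which the four O-benzyl groups are cleaved first and palladium then cuts the benzylic bond of each arylcyclopropane that is least substituted and most accessible (C7–C9, C7'–C9'), so C9 and C9' become methyl groups and C7 and C7' become CH2; C8 and C8' keep their configuration because none of their bonds is broken, and their descriptor changes from S to R only through the CIP ranking.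

**Compound list**
1 | 3,4-dihydroxy-5-methoxybenzaldehyde (5-hydroxyvanillin) | COc1cc(C=O)cc(O)c1O | starting material
2 | benzyl bromide | BrCc1ccccc1 | starting material
3 | 3,4-bis(benzyloxy)-5-methoxybenzaldehyde | COc1cc(C=O)cc(OCc2ccccc2)c1OCc1ccccc1 | intermediate
4 | bis[(pinacolato)boryl]methane [2,2'-methylenebis(4,4,5,5-tetramethyl-1,3,2-dioxaborolane)] | CC1(C)OB(CB2OC(C)(C)C(C)(C)O2)OC1(C)C | starting material
5 | 2-{(E)-2-[3,4-bis(benzyloxy)-5-methoxyphenyl]ethenyl}-4,4,5,5-tetramethyl-1,3,2-dioxaborolane | COc1cc(/C=C/B2OC(C)(C)C(C)(C)O2)cc(OCc2ccccc2)c1OCc1ccccc1 | intermediate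
6 | 1,2-bis(benzyloxy)-5-[(E)-2-iodoethenyl]-3-methoxybenzene | COc1cc(/C=C/I)cc(OCc2ccccc2)c1OCc1ccccc1 | intermediate
7 | (1E,3E)-1,4-bis[3,4-bis(benzyloxy)-5-methoxyphenyl]buta-1,3-diene | COc1cc(/C=C/C=C/c2cc(OC)c(OCc3ccccc3)c(OCc3ccccc3)c2)cc(OCc2ccccc2)c1OCc1ccccc1 | intermediate
8 | diiodomethane | ICI | starting material
9 | (1R,2S)-1-[3,4-bis(benzyloxy)-5-methoxyphenyl]-2-{(E)-2-[3,4-bis(benzyloxy)-5-methoxyphenyl]ethenyl}cyclopropane (vinylcyclopropane, not isolated) | COc1cc([C@@H]2C[C@H]2/C=C/c2cc(OC)c(OCc3ccccc3)c(OCc3ccccc3)c2)cc(OCc2ccccc2)c1OCc1ccccc1 | intermediate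
10 | (1S,1'S,2R,2'R)-2,2'-bis[3,4-bis(benzyloxy)-5-methoxyphenyl]-1,1'-bi(cyclopropane) | COc1cc([C@@H]2C[C@H]2[C@@H]2C[C@H]2c2cc(OC)c(OCc3ccccc3)c(OCc3ccccc3)c2)cc(OCc2ccccc2)c1OCc1ccccc1 | intermediate
11 | 5,5'-[(1S,1'S,2R,2'R)-1,1'-bi(cyclopropane)-2,2'-diyl]bis(3-methoxybenzene-1,2-diol) (tetraphenol bis-cyclopropane, not isolated) | COc1cc([C@@H]2C[C@H]2[C@@H]2C[C@H]2c2cc(OC)c(O)c(O)c2)cc(O)c1O | intermediate
12 | 5-[(2R)-2-{(1S,2R)-2-(3,4-dihydroxy-5-methoxyphenyl)cyclopropyl}propyl]-3-methoxybenzene-1,2-diol (half-opened tetraphenol, not isolated) | COc1cc(C[C@@H](C)[C@@H]2C[C@H]2c2cc(OC)c(O)c(O)c2)cc(O)c1O | intermediate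
13 | sauriol A, 5,5'-[(2R,3R)-2,3-dimethylbutane-1,4-diyl]bis(3-methoxybenzene-1,2-diol) | COc1cc(C[C@@H](C)[C@H](C)Cc2cc(O)c(O)c(OC)c2)cc(O)c1O | target

**Step count and risks**
Total step count: 6. Longest linear sequence: 6 steps (1 → 3 → 5 → 6 → 7 → 10 → 13).

Steps most likely to fail:

1. Step 5 (Proposed new method). The process at risk is enantioface selection. A trans-disubstituted styrenyl alkene without a directing group may be discriminated only weakly by the dipeptide-bound carbenoid, the many ether oxygens of 7 may compete with the ligand for zinc, and ligand-free carbenoid would add without selectivity. The second transfer may also stall at 9. Fallback with known chemistry, from 7 back to 10: twofold cyclopropanation with the achiral Furukawa reagent (Et2Zn, CH2I2, CH2Cl2, 0 °C), a stereospecific Simmons–Smith reaction, should give the trans,trans bis-cyclopropanes as racemate plus meso form. That is 10 together with its enantiomer (1R,1'R,2S,2'S)-2,2'-bis[3,4-bis(benzyloxy)-5-methoxyphenyl]-1,1'-bi(cyclopropane) F1 and the meso (1R,1'S,2S,2'R)-2,2'-bis[3,4-bis(benzyloxy)-5-methoxyphenyl]-1,1'-bi(cyclopropane) F2. F2 is a diastereomer and is removed on silica or by crystallisation; 10 is separated from F1 by preparative chromatography on a polysaccharide-based chiral stationary phase and then enters step 6. If the two transfers are uncorrelated, at most a quarter of the material can end as 10.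

2. Step 6. Processes at risk: palladium may also cut the more substituted benzylic bond C7–C8 (straight-chain isomers), reversible β-hydride elimination on the metal surface may erode the configuration at C8 and C8', and ring opening may stall at 12. Fallback, from 10 to 13: oxymercuration–demercuration followed by benzylic C–O hydrogenolysis. Hg(OAc)2 in MeOH at room temperature should open each arylcyclopropane as an electrophile, with divalent mercury bonding to the least substituted ring carbon C9 and methanol entering at the benzylic carbon C7 that best carries positive charge. This gives the bis(organomercurial) (2S,3S)-2,3-bis[(acetoxymercurio)methyl]-1,4-bis[3,4-bis(benzyloxy)-5-methoxyphenyl]-1,4-dimethoxybutane F3 (epimers at the two methoxy-bearing carbons). Alkaline NaBH4 in the same flask replaces mercury by hydrogen and should give the bis(benzylic methyl ether) (2S,3S)-1,4-bis[3,4-bis(benzyloxy)-5-methoxyphenyl]-1,4-dimethoxy-2,3-dimethylbutane F4. H2 over Pd(OH)2/C (EtOAc/EtOH, rt) then removes the two benzylic methoxy groups and the four benzyl ethers and leads to 13. C8 and C8' take part in none of these bond changes; the descriptor S in F3 and F4 against R in 13 follows from the CIP ranking, not from an inversion.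

3. Step 3. Process at risk: iodination through a β-iodo benzylic cation stabilised by the electron-rich ring can erode the E geometry, and the activated ring may be iodinated. Fallback, from 3 to 6: Takai olefination (CHI3, CrCl2, THF, 0 °C → rt) converts the aldehyde directly into the E-iodoalkene through a geminal dichromium species and does not depend on boron; it makes no compound outside the list (F0). 6 then enters step 4 as before.

**Further compounds**
F1 | step 5 | (1R,1'R,2S,2'S)-2,2'-bis[3,4-bis(benzyloxy)-5-methoxyphenyl]-1,1'-bi(cyclopropane) (enantiomer of 10) | COc1cc([C@H]2C[C@@H]2[C@H]2C[C@@H]2c2cc(OC)c(OCc3ccccc3)c(OCc3ccccc3)c2)cc(OCc2ccccc2)c1OCc1ccccc1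
F2 | step 5 | (1R,1'S,2S,2'R)-2,2'-bis[3,4-bis(benzyloxy)-5-methoxyphenyl]-1,1'-bi(cyclopropane) (meso) | COc1cc([C@@H]2C[C@H]2[C@H]2C[C@@H]2c2cc(OC)c(OCc3ccccc3)c(OCc3ccccc3)c2)cc(OCc2ccccc2)c1OCc1ccccc1
F3 | step 6 | (2S,3S)-2,3-bis[(acetoxymercurio)methyl]-1,4-bis[3,4-bis(benzyloxy)-5-methoxyphenyl]-1,4-dimethoxybutane (epimers at C1 and C4) | COc1cc(C(OC)[C@@H](C[Hg]OC(C)=O)[C@H](C[Hg]OC(C)=O)C(OC)c2cc(OC)c(OCc3ccccc3)c(OCc3ccccc3)c2)cc(OCc2ccccc2)c1OCc1ccccc1
F4 | step 6 | (2S,3S)-1,4-bis[3,4-bis(benzyloxy)-5-methoxyphenyl]-1,4-dimethoxy-2,3-dimethylbutane (epimers at C1 and C4) | COc1cc(C(OC)[C@@H](C)[C@H](C)C(OC)c2cc(OC)c(OCc3ccccc3)c(OCc3ccccc3)c2)cc(OCc2ccccc2)c1OCc1ccccc1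
F0 | step 3 | none | none
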